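Of the starting material charged to a closed, stirred flask with enzyme, target and side product together hold 99.8 % at the last zeta reading, 98.8 % at the last eta reading and 100 % at the last beta reading. So the balance closes near the whole charge, and one number, the ratio of the two shares, describes a finished run.

| flask | starting material | enzyme | remark | time |
|---|---|---|---|---|
| zeta | 0.10 M | 0.038 mol% | run made earlier |  |
| eta | 0.10 M | 0.15 mol% | run made earlier |  |
| beta | 0.20 M | 0.077 mol% | run made earlier |  |
| flask | 0.10 M | 0.077 mol% |  | 3.0 h |

| run | time / h | target / % | side product / % |
|---|---|---|---|
| zeta | 0.417 | 30.3 | 60.2 |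
| zeta | 0.833 | 28.6 | 71.2 |
| zeta | 1.33 | 28.7 | 71.2 |
| zeta | 1.50 | 29.0 | 71.5 |
| zeta | 2.00 | 28.3 | 71.6 |
| zeta | 2.50 | 28.4 | 71.4 |
| eta | 0.200 | 56.8 | 35.4 |
| eta | 0.333 | 59.2 | 39.9 |
| eta | 0.500 | 58.7 | 41.1 |
| eta | 0.833 | 58.5 | 40.1 |
| eta | 1.33 | 58.9 | 41.7 |
| eta | 2.50 | 58.1 | 40.7 |
| beta | 0.500 | 46.8 | 53.8 |
| beta | 1.00 | 46.1 | 53.2 |
| beta | 1.33 | 46.5 | 53.8 |
| beta | 2.00 | 46.6 | 53.5 |
| beta | 2.50 | 46.7 | 53.6 |

(standard deviation of a reading: 0.5 percentage points)

* the state of affairs at 3.0 h: stopped, and by what, or still going (all of the starting material has reacted / it is still moving / no working catalyst is left / forward and back rates have come level)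
* how much target there is at 3.0 h, in percent of the starting material charged
* how much side product there is at 3.0 h, in percent of the starting material charged

- percentages count the starting material that a species holds: one side product counts as two
- a reading or a percentage of target counts all its forms, free or not
- the reaction counts as stopped when no species that holds the starting material changes by six tenths of a point or more over the second half of the time

Is the flask finished at 3.0 h? Zeta has less enzyme than the flask at the same starting concentration, yet it already reads 99.8 % in total at 0.833 h. The flask's time is 3.60 times that, so complete reaction of the starting material is expected.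

What moves the split? Zeta and eta share the flask's concentration and differ in enzyme. Their split ratio r, target over side product at the last reading, reads 0.398 and 1.43. The split exponent, the logarithm of the rise in r divided by the logarithm of the rise in loading, reads 0.931, just under one.

What does the flask get? Its loading is 2.03 times zeta's, so this reckoning gives r = 0.767. That means 43.4 % target and 56.6 % side product.

The forecast, reached by its own route, says all of the starting material has reacted, with 43.3 % target and 56.7 % side product; for the end it reasons: “Target plus side product reaches about 100% in every run, and the readings go flat early”.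

The flask gives all of the starting material has reacted, with 43.7 % target and 56.3 % side product, so r = 0.776 against the reckoned 0.767.

    starting material + target → side product (k = 0.0754 M⁻¹ s⁻¹)
    starting material + enzyme ⇌ complex (K = 3.37 M⁻¹, k = 4790 M⁻¹ s⁻¹)
    starting material + target ⇌ idle adduct, settled at all times (K = 39.0 M⁻¹)
    complex → enzyme + target (k = 12.3 s⁻¹)

The neighbour flask has the same recipe with 0.31 mol% of enzyme, more than eta had. The split exponent carries zeta's ratio to r = 2.81 there, which is 73.8 % target. The neighbour flask gives 73.2 % target and 26.8 % side product at 3.00 h.

Readings and results stem from a simulated flask on assumed constants; the scatter is artificial.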